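**Compound numbering used throughout:** 1 guaiacol; 2 dibromoguaiacol; 3 5‑bromo‑2‑fluorobenzaldehyde; 4 diaryl ether aldehyde; 5 aryl formate; 6 monobromo ring A–ring B phenol; 7 tribromo ring A–ring B phenol; 8 vinyl ether; 9 dibromoethyl ether; 10 (Z)‑bromovinyl ether; 11 terminal ynol ether; 12 lithium acetylide; 13 silyl ynol ether; 14 coumalic acid; 15 5‑bromo‑2‑pyrone; 16 bridged lactone; 17 aryl silane; 18 O‑methyl ether of the target; 19 bromoiesol B.

## Analysis of the target

Bromoiesol B (19) is an achiral triaryl bis‑ether: three benzene rings joined in a row by two oxygen atoms, with no stereocenter and no ring fusion. Ring A is a phenol with the first ether oxygen ortho to the hydroxyl and bromines ortho and para to that oxygen. Ring B, in the middle, carries the two ether oxygens on adjacent carbons, then three contiguous bromines and one hydrogen; ring C is a 4‑bromo‑2‑iodophenyl group. The six C–Br bonds and the weak C–I bond exclude alkyllithium reagents, dissolving metals and low‑valent palladium, nickel or copper catalysts late in the synthesis, and the free phenol must stay masked while electrophiles are in use. The difficulty is regiochemical and steric. Every halogen has to be placed without scrambling, and the oxygen between ring B and ring C sits on a ring B carbon flanked by a bromine‑bearing carbon and by the carbon that carries the ring A ether, while its ring C partner has an ortho iodine. Ring C has no activating group for SNAr, and a metal‑catalysed arylation would have to choose one C–halogen bond among several. The strategy rests on building ring C on that oxygen instead of coupling it: the oxygen‑bearing C1 and the iodine‑bearing C2 of ring C come from an O‑bound alkyne, and the other four carbons from C3–C6 of 5‑bromo‑2‑pyrone (15), whose C5 bromine ends para to oxygen.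

## Retrosynthetic reasoning

19 to 18: the O–CH3 bond of ring A is the last bond made to be broken. The methyl group is the one that guaiacol (1) already carries; it keeps the ring A oxygen from competing in the ether formation, the vinylation and the electrophilic iodination. The forward step is a Lewis‑acid demethylation that leaves diaryl ethers and aryl halides alone.

18 to 17: the C–I bond is exchanged for a C–Si bond. Iodine is the most fragile substituent, so it enters last, and an ipso substitution at silicon fixes its position without relying on directing effects among three halogenated rings.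

17 to 13 and 15: ring C is cut at the bond between its oxygen‑bearing carbon and the neighbouring CH, and at the bond between its silicon‑bearing carbon and the neighbouring CH. This leaves the crowded ring B–oxygen bond untouched and places the oxygen on an sp carbon of 13. The four remaining ring carbons and the para bromine come from 15, so no aryl–oxygen coupling is needed at the hindered oxygen. The forward reaction must add the alkyne across C3 and C6 of 15 in one orientation and then aromatise by losing the lactone bridge of 16.

13 to 7 (through 12, 11, 10, 9 and 8): the C–Si bond, the triple bond and the O–vinyl bond are taken apart in turn. A vinyl group is the smallest carbon unit that can be delivered to the hindered oxygen of 7. Bromine addition and two dehydrobrominations raise it to the alkyne without organolithium reagents, which the aryl bromides would not survive.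

7 to 6: two C–Br bonds of ring B are cut, those ortho and para to the hydroxyl. The hydroxyl of 6 directs exactly to these two positions, and the bromine between them is already present, so the three contiguous bromines arise from one directed bromination.

6 to 4 (through 5): the phenolic C–O bond is traced back to a formyl group. The formyl group first activates the fluoride displacement and is then converted into the hydroxyl by an oxidative aryl migration.

4 to 2 and 3: the ring A–oxygen–ring B link is cut at the O–C(ring B) bond. At this stage ring B is unhindered and activated, so an uncatalysed SNAr suffices. Ring A must already carry its bromines, because after ether formation the methoxy group would direct bromination to the wrong positions.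

2 to 1, and 15 to 14: the two ring A bromines go in ortho and para to the free hydroxyl of 1, and 15 comes from coumalic acid (14) by replacing the carboxyl group at C5 with bromine.

## Alternatives that were turned down

Alternative 1: Ring B is cut at two of its C–C bonds and made by cycloaddition of the alkynyl boronate ynol ether A3 (the ring C phenol on a borylated alkyne) with 2,3,4‑tribromothiophene 1,1‑dioxide A2. Cheletropic loss of the sulfonyl bridge would give the ring B boronate A1, which already carries ring C.
- For: it is the most convergent plan, and on that point stronger than the chosen route. All three ring B bromines arrive in one piece, and the hindered ring B–oxygen–ring C link is never made by arylation.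
- Against: A2 is not a stock compound. An electron‑poor tribromothiophene resists S‑oxidation, and a thiophene dioxide with a free alpha position tends to dimerise. The orientation of an unsymmetrical diene with an unsymmetrical alkyne is backed only by sterics. A3 combines two sensitive functions and an aryl iodide that must survive acetylide chemistry and heating.
- Decisive weakness: after the key step, the boron of A1 still has to become the oxygen link to ring A. That means an oxidative copper coupling between a hindered boronate and the hindered phenol 2, in the presence of an aryl iodide.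
- Comparison: the chosen route makes that same ring A–ring B link first, by SNAr on an unhindered ring, and gives up some convergence for it.

Alternative 2: Ring A is cut at two C–C bonds and formed from 3,5‑dibromo‑2‑pyrone A5 and the alkynyl boronate ynol ether A6 built on the ring B–ring C half. Decarboxylation would give the ring A boronate A4, and oxidation of the C–B bond would give 19 directly.
- For: the diene is well behaved and brings both ring A bromines. The end game is stronger than in the chosen route, since one oxidation delivers the free phenol with no protecting group and no separate iodination.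
- Against: the cycloaddition is spent on the ring A–ring B oxygen, which a plain SNAr can make. The hindered ring B–ring C ether must then be made by a conventional arylation inside A6.
- With that oxygen etherified, ring B has lost the hydroxyl that directs its two extra bromines. A hydroxyl on the other oxygen‑bearing carbon would send them to the wrong positions.
- The iodine is carried through base and heat. The boryl group is a pi acceptor on the alkyne carbon that has to lead bond formation, and the pyrone carbon that meets the aryloxy carbon bears a bromine.
- Comparison: the chosen route needs two more finishing steps, but it uses the cycloaddition at the oxygen that is hard to arylate and keeps iodine out until the end.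

Alternative 3: The ring C–oxygen bond and the adjacent C–I bond are cut together. A fluoride source would release the aryne from the silyl triflate A8, the caesium phenoxide of 7 would add to it, and the resulting aryl anion would take iodine from perfluorohexyl iodide A9. The product is the O‑methyl ether A7, the same compound as 18.
- For: it is clearly the shortest plan, one step from 7 to 18 against five in the chosen route. An aryne is reactive enough to accept a hindered, weakly nucleophilic phenoxide.
- Against: the bromine of the aryne is meta to one aryne carbon and para to the other, so it polarises the triple bond only weakly and both orientations of addition are expected. The two regioisomeric hexahalogenated triaryl ethers would be very hard to separate.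
- The aryl anion can also be protonated before it finds iodine, and the poor nucleophile competes with fluoride and adventitious water for the aryne.
- Comparison: the chosen route is longer, but the positions of oxygen, bromine and iodine on ring C follow from the connectivity of 13 and 15 and from an ipso substitution, not from a weak substituent effect.

Key step: step 9

Remark on the chemistry: the dehydrobromination in step 6 is assumed to give mainly the Z bromovinyl ether, as 1,2‑dibromoethyl ethers usually do; both geometrical isomers lead to the same alkyne in step 7.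

## Route

Step 1
Reactants: 1 guaiacol (2‑methoxyphenol)
Product: 2 2,4‑dibromo‑6‑methoxyphenol
Conditions: Br2 (2.05 equiv), AcOH, 10 → 20 °C
Reagents that add atoms: bromine, BrBr
Why: Electrophilic aromatic bromination; the free hydroxyl is the strongest donor and sends the two bromines to its para and its free ortho position, which later lie para and ortho to the ring A ether oxygen. Two equivalents are used so that the position para to the methoxy group stays free.

Step 2
Reactants: 2 2,4‑dibromo‑6‑methoxyphenol; 3 5‑bromo‑2‑fluorobenzaldehyde
Product: 4 5‑bromo‑2‑(2,4‑dibromo‑6‑methoxyphenoxy)benzaldehyde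
Conditions: K2CO3, DMAc, 130 °C
Reagents that add atoms: none
Why: Nucleophilic aromatic substitution (SNAr); the ortho formyl group stabilises the Meisenheimer adduct and fluoride leaves, so the hindered phenoxide of 2 attacks only C2 of 3, whose bromine is meta to the formyl group and is not displaced. The ether is made here because ring B is still unhindered and no metal catalyst is needed.

Step 3
Reactants: 4 5‑bromo‑2‑(2,4‑dibromo‑6‑methoxyphenoxy)benzaldehyde
Product: 6 5‑bromo‑2‑(2,4‑dibromo‑6‑methoxyphenoxy)phenol, via aryl formate 5 (not isolated)
Conditions: mCPBA, CH2Cl2, 40 °C; then K2CO3 (cat.), MeOH, 20 °C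
Reagents that add atoms: mCPBA (3‑chloroperoxybenzoic acid), O=C(OO)c1cccc(Cl)c1
Why: Baeyer–Villiger oxidation of an aryl aldehyde (Dakin type); in the Criegee adduct the aryl group, made electron‑rich by its ortho aryloxy substituent, migrates in preference to hydride and gives formate 5, which methanol transesterifies to the phenol. The aryl bromides and the deactivated anisole ring are inert to the peracid.

Step 4
Reactants: 6 5‑bromo‑2‑(2,4‑dibromo‑6‑methoxyphenoxy)phenol
Product: 7 2,3,4‑tribromo‑6‑(2,4‑dibromo‑6‑methoxyphenoxy)phenol
Conditions: Br2 (2.1 equiv), AcOH, 20 °C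
Reagents that add atoms: bromine, BrBr
Why: Electrophilic aromatic bromination directed by the new hydroxyl to its para and free ortho positions, which flank the bromine already present and complete the three contiguous bromines of ring B. Ring A is deactivated by two bromines, and the last ring B hydrogen is meta to the hydroxyl.

Step 5
Reactants: 7 2,3,4‑tribromo‑6‑(2,4‑dibromo‑6‑methoxyphenoxy)phenol
Product: 8 1,2,3‑tribromo‑5‑(2,4‑dibromo‑6‑methoxyphenoxy)‑4‑(ethenyloxy)benzene
Conditions: 2,4,6‑trivinylcyclotriboroxane·pyridine (0.7 equiv), Cu(OAc)2 (2 equiv), pyridine, CH2Cl2, air, 20 °C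
Reagents that add atoms: 2,4,6‑trivinylcyclotriboroxane–pyridine complex, C=CB1OB(C=C)OB(C=C)O1.c1ccncc1
Why: Copper‑mediated oxidative O‑vinylation of a phenol with a vinylboron reagent (Chan–Lam coupling); the vinyl group is transferred to copper and C–O reductive elimination from a trivalent copper phenoxide forms the ether at 20 °C, where divalent copper does not insert into aryl bromides. Vinyl is the smallest sp2 carbon unit that can be brought to the crowded oxygen.

Step 6
Reactants: 8 1,2,3‑tribromo‑5‑(2,4‑dibromo‑6‑methoxyphenoxy)‑4‑(ethenyloxy)benzene
Product: 10 1,2,3‑tribromo‑4‑[(Z)‑2‑bromoethenyloxy]‑5‑(2,4‑dibromo‑6‑methoxyphenoxy)benzene, via dibromoethyl ether 9 (not isolated)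
Conditions: Br2 (1.0 equiv), CH2Cl2, −78 °C; then DBU (1.5 equiv), −78 → 20 °C
Reagents that add atoms: bromine, BrBr
Why: Bromine adds to the electron‑rich enol ether double bond at −78 °C far faster than it attacks the deactivated rings. The alpha‑bromo ether 9 then loses HBr by ionisation to the oxocarbenium ion and deprotonation by the amidine base (dehydrohalogenation), which should give mainly the Z 2‑bromovinyl ether.

Step 7
Reactants: 10 1,2,3‑tribromo‑4‑[(Z)‑2‑bromoethenyloxy]‑5‑(2,4‑dibromo‑6‑methoxyphenoxy)benzene
Product: 13 trimethyl{[2,3,4‑tribromo‑6‑(2,4‑dibromo‑6‑methoxyphenoxy)phenoxy]ethynyl}silane, via terminal ynol ether 11 (not isolated), via lithium acetylide 12 (not isolated)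
Conditions: KOtBu (1.3 equiv), THF, −40 → 0 °C; then LiN(SiMe3)2 (2.5 equiv), −78 °C; then Me3SiCl (4 equiv), −78 → 0 °C
Reagents that add atoms: chlorotrimethylsilane, C[Si](C)(C)Cl
Why: Anti E2 elimination of HBr from the Z bromovinyl ether gives the aryl ethynyl ether, the classical way to aryloxyacetylenes. The hindered silylamide, too weak a base to metalate the bromoarene rings, deprotonates the terminal alkyne, and the acetylide is silylated on carbon. Alkyllithium reagents are avoided because of bromine–lithium exchange, and the labile terminal ynol ether is not isolated.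

Step 8
Reactants: 14 coumalic acid (2‑oxo‑2H‑pyran‑5‑carboxylic acid)
Product: 15 5‑bromo‑2H‑pyran‑2‑one
Conditions: NBS (1.05 equiv), LiOAc (0.2 equiv), MeCN/H2O, 20 °C
Reagents that add atoms: N‑bromosuccinimide, O=C1CCC(=O)N1Br
Why: Bromodecarboxylation (Hunsdiecker‑type halodecarboxylation of a vinylogous carboxylate); the carboxylate is brominated at C5, the nucleophilic pyrone position that bears the carboxyl group, and the adduct loses CO2. One equivalent of NBS limits a second bromination at C3.

Step 9
Reactants: 13 trimethyl{[2,3,4‑tribromo‑6‑(2,4‑dibromo‑6‑methoxyphenoxy)phenoxy]ethynyl}silane; 15 5‑bromo‑2H‑pyran‑2‑one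
Product: 17 {5‑bromo‑2‑[2,3,4‑tribromo‑6‑(2,4‑dibromo‑6‑methoxyphenoxy)phenoxy]phenyl}trimethylsilane, via bridged lactone 16 (not isolated)
Conditions: 15 (3 equiv), BHT (cat.), PhMe, 130 °C, sealed tube
Reagents that add atoms: none
Why: Thermal inverse‑electron‑demand Diels–Alder reaction of a 2‑pyrone with an electron‑rich alkyne followed by retro‑[4+2] loss of CO2, the established way from 2‑pyrones and alkynes to benzenes. The ynol ether adds across C3 and C6 of the electron‑poor bromopyrone in a concerted but asynchronous [4+2] cycloaddition to give the bridged lactone 16; both new C–C bonds form in this one intermolecular cycloaddition, so ring C closes by cycloaddition and not by cyclisation of a chain. At the reaction temperature 16 should extrude CO2 in a cycloreversion driven by aromatisation, and the six‑membered carbocycle that remains is ring C. The two bridgehead stereocenters of 16 form as a racemate and both vanish with CO2, so no stereocenter has to be controlled. The selectivity needed is regiochemical: the silicon‑bearing carbon must bond to C6 of the pyrone and the oxygen‑bearing carbon to C3. The ynol ether is polarised so that the carbon beta to oxygen, the silylated one, is the nucleophilic end, and the positive charge that builds on the oxygen‑bearing carbon in the transition state is stabilised by the oxygen lone pair and by the adjacent C–Si bond; C6, the vinylogous acyl position next to the ring oxygen, is the electrophilic end of the diene, as in additions of enol ethers to bromopyrones. This orientation puts the pyrone bromine para to the ether oxygen and silicon ortho to it. The aryl ynol ether has no beta hydrogen on the oxygen substituent and cannot fragment to a ketene, and the linear alkyne holds the reacting carbons clear of the two ortho substituents of ring B.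

Step 10
Reactants: 17 {5‑bromo‑2‑[2,3,4‑tribromo‑6‑(2,4‑dibromo‑6‑methoxyphenoxy)phenoxy]phenyl}trimethylsilane
Product: 18 1,2,3‑tribromo‑4‑(4‑bromo‑2‑iodophenoxy)‑5‑(2,4‑dibromo‑6‑methoxyphenoxy)benzene
Conditions: ICl (1.05 equiv), CH2Cl2, −78 → 0 °C
Reagents that add atoms: iodine monochloride, ClI
Why: Ipso‑iododesilylation (electrophilic aromatic substitution at the silicon‑bearing carbon); the Wheland intermediate is stabilised by the C–Si bond and by the ortho ether oxygen, so iodine should enter exactly where silicon was, faster than ICl attacks any C–H position of the deactivated rings. The phenol is still methylated and cannot be iodinated.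

Step 11
Reactants: 18 1,2,3‑tribromo‑4‑(4‑bromo‑2‑iodophenoxy)‑5‑(2,4‑dibromo‑6‑methoxyphenoxy)benzene
Product: 19 bromoiesol B, 3,5‑dibromo‑2‑[3,4,5‑tribromo‑2‑(4‑bromo‑2‑iodophenoxy)phenoxy]phenol
Conditions: BBr3 (3 equiv), CH2Cl2, −78 → 20 °C; then H2O
Reagents that add atoms: none
Why: Lewis‑acid cleavage of an aryl methyl ether; BBr3 coordinates the methoxy oxygen and bromide removes the methyl group by SN2 substitution. The two diaryl ether links offer no sp3 carbon to attack and the aryl halides are inert, so aqueous work‑up should give the target.

## Compound list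

1 | guaiacol (2‑methoxyphenol) | COc1ccccc1O | starting material
2 | 2,4‑dibromo‑6‑methoxyphenol | COc1cc(Br)cc(Br)c1O | intermediate
3 | 5‑bromo‑2‑fluorobenzaldehyde | O=Cc1cc(Br)ccc1F | starting material
4 | 5‑bromo‑2‑(2,4‑dibromo‑6‑methoxyphenoxy)benzaldehyde | COc1cc(Br)cc(Br)c1Oc1ccc(Br)cc1C=O | intermediate
5 | 5‑bromo‑2‑(2,4‑dibromo‑6‑methoxyphenoxy)phenyl formate | COc1cc(Br)cc(Br)c1Oc1ccc(Br)cc1OC=O | intermediate
6 | 5‑bromo‑2‑(2,4‑dibromo‑6‑methoxyphenoxy)phenol | COc1cc(Br)cc(Br)c1Oc1ccc(Br)cc1O | intermediate
7 | 2,3,4‑tribromo‑6‑(2,4‑dibromo‑6‑methoxyphenoxy)phenol (ring A–ring B phenol) | COc1cc(Br)cc(Br)c1Oc1cc(Br)c(Br)c(Br)c1O | intermediate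
8 | 1,2,3‑tribromo‑5‑(2,4‑dibromo‑6‑methoxyphenoxy)‑4‑(ethenyloxy)benzene | COc1cc(Br)cc(Br)c1Oc1cc(Br)c(Br)c(Br)c1OC=C | intermediate
9 | 1,2,3‑tribromo‑4‑(1,2‑dibromoethoxy)‑5‑(2,4‑dibromo‑6‑methoxyphenoxy)benzene (racemic) | COc1cc(Br)cc(Br)c1Oc1cc(Br)c(Br)c(Br)c1OC(Br)CBr | intermediate
10 | 1,2,3‑tribromo‑4‑[(Z)‑2‑bromoethenyloxy]‑5‑(2,4‑dibromo‑6‑methoxyphenoxy)benzene | COc1cc(Br)cc(Br)c1Oc1cc(Br)c(Br)c(Br)c1O/C=C\Br | intermediate
11 | 1,2,3‑tribromo‑5‑(2,4‑dibromo‑6‑methoxyphenoxy)‑4‑(ethynyloxy)benzene | COc1cc(Br)cc(Br)c1Oc1cc(Br)c(Br)c(Br)c1OC#C | intermediate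
12 | lithium acetylide of 11 | COc1cc(Br)cc(Br)c1Oc1cc(Br)c(Br)c(Br)c1OC#C[Li] | intermediate
13 | trimethyl{[2,3,4‑tribromo‑6‑(2,4‑dibromo‑6‑methoxyphenoxy)phenoxy]ethynyl}silane | COc1cc(Br)cc(Br)c1Oc1cc(Br)c(Br)c(Br)c1OC#C[Si](C)(C)C | intermediate
14 | coumalic acid (2‑oxo‑2H‑pyran‑5‑carboxylic acid) | O=C(O)c1ccc(=O)oc1 | starting material
15 | 5‑bromo‑2H‑pyran‑2‑one | O=c1ccc(Br)co1 | intermediate
16 | 7‑bromo‑5‑[2,3,4‑tribromo‑6‑(2,4‑dibromo‑6‑methoxyphenoxy)phenoxy]‑6‑(trimethylsilyl)‑2‑oxabicyclo[2.2.2]octa‑5,7‑dien‑3‑one (racemic, one enantiomer drawn) | COc1cc(Br)cc(Br)c1Oc1cc(Br)c(Br)c(Br)c1OC1=C([Si](C)(C)C)[C@H]2OC(=O)[C@@H]1C=C2Br | intermediate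
17 | {5‑bromo‑2‑[2,3,4‑tribromo‑6‑(2,4‑dibromo‑6‑methoxyphenoxy)phenoxy]phenyl}trimethylsilane | COc1cc(Br)cc(Br)c1Oc1cc(Br)c(Br)c(Br)c1Oc1ccc(Br)cc1[Si](C)(C)C | intermediate
18 | 1,2,3‑tribromo‑4‑(4‑bromo‑2‑iodophenoxy)‑5‑(2,4‑dibromo‑6‑methoxyphenoxy)benzene (O‑methyl ether of the target) | COc1cc(Br)cc(Br)c1Oc1cc(Br)c(Br)c(Br)c1Oc1ccc(Br)cc1I | intermediate
19 | bromoiesol B, 3,5‑dibromo‑2‑[3,4,5‑tribromo‑2‑(4‑bromo‑2‑iodophenoxy)phenoxy]phenol | Oc1cc(Br)cc(Br)c1Oc1cc(Br)c(Br)c(Br)c1Oc1ccc(Br)cc1I | target

## Step count and least certain steps

Total step count: 11. Longest linear sequence: 10 steps (steps 1–7 and 9–11, from guaiacol); step 8 is a one‑step side branch.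

**Step 9 (key step).** The aryloxy group of 13 is a weaker donor than an alkoxy group and the silyl group adds bulk, so the cycloaddition may be slow at temperatures the components tolerate. The likely failures are slow cycloaddition with competing self‑reaction of the pyrone, thermal oligomerisation of the ynol ether, and partial loss of regiocontrol. The fallback gives up building ring C and attaches it as an SNAr‑activated arene, using only known reactions.
- It sets out from 7. Treatment with 4‑bromo‑1‑fluoro‑2‑nitrobenzene (O=[N+]([O-])c1cc(Br)ccc1F) and K2CO3 in DMSO at 90 °C should give 1,2,3‑tribromo‑4‑(4‑bromo‑2‑nitrophenoxy)‑5‑(2,4‑dibromo‑6‑methoxyphenoxy)benzene F1.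
- Iron powder and NH4Cl in aqueous ethanol reduce the nitro group to 5‑bromo‑2‑[2,3,4‑tribromo‑6‑(2,4‑dibromo‑6‑methoxyphenoxy)phenoxy]aniline F2.
- Diazotisation with NaNO2 and p‑toluenesulfonic acid in aqueous acetonitrile gives the arenediazonium p‑toluenesulfonate F3, which KI converts in the same flask (Sandmeyer‑type iodination) into 18.
- The route is rejoined at 18, before step 11. Both ring B positions ortho to the bridging oxygen are substituted, which blocks Pschorr‑type ring closure.

**Step 7.** The strong bases may metalate the polybrominated rings, followed by bromine migration, and the terminal ynol ether may polymerise before it is silylated. The fallback sets out from 10 and separates the two events.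
- The elimination is run alone (KOtBu, THF, −40 → 0 °C) and 11 is isolated quickly over deactivated alumina.
- The C‑silylation is then done without any amide base, through a catalytic zinc acetylide (Zn(OTf)2 as catalyst, Et3N, Me3SiOTf, CH2Cl2, 20 °C), and returns to 13.
- No compound outside the list is made (entry F0).

**Step 5.** Vinyl transfer to a phenoxide that is both doubly ortho‑substituted and weakly nucleophilic may be slow, so that the vinylboron reagent is consumed by protodeboronation first. The fallback sets out from 7 and forms the O–C bond by SN2 alkylation.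
- Excess 1,2‑dibromoethane (BrCCBr) and K2CO3 in DMF at 70 °C give 1,2,3‑tribromo‑4‑(2‑bromoethoxy)‑5‑(2,4‑dibromo‑6‑methoxyphenoxy)benzene F4.
- E2 elimination with KOtBu in THF at 0 °C returns to 8.

**Step 2.** The fluoride of 3 is activated only by a formyl group, and the phenoxide of 2 is hindered, so the substitution may stall while the aldehyde degrades under hot basic conditions. The fallback sets out from 2 and uses a nitro‑activated partner.
- 4‑Bromo‑1‑fluoro‑2‑nitrobenzene and K2CO3 in DMF at 80 °C give 1,5‑dibromo‑2‑(4‑bromo‑2‑nitrophenoxy)‑3‑methoxybenzene F5.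
- Iron powder and NH4Cl in aqueous ethanol give 5‑bromo‑2‑(2,4‑dibromo‑6‑methoxyphenoxy)aniline F6.
- NaNO2 in aqueous H2SO4 at 0 °C gives 5‑bromo‑2‑(2,4‑dibromo‑6‑methoxyphenoxy)benzenediazonium hydrogensulfate F7.
- Hydroxydediazoniation with Cu(NO3)2 and Cu2O in water at 20 °C returns to 6, before step 4. Both ortho positions of ring A are substituted, which disfavours ring closure onto ring A, though capture of the reactive aryl intermediate by the neighbouring methoxy oxygen remains the weak point of this detour.

## Further compounds

F1 | step 9 | 1,2,3‑tribromo‑4‑(4‑bromo‑2‑nitrophenoxy)‑5‑(2,4‑dibromo‑6‑methoxyphenoxy)benzene | COc1cc(Br)cc(Br)c1Oc1cc(Br)c(Br)c(Br)c1Oc1ccc(Br)cc1[N+](=O)[O-]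
F2 | step 9 | 5‑bromo‑2‑[2,3,4‑tribromo‑6‑(2,4‑dibromo‑6‑methoxyphenoxy)phenoxy]aniline | COc1cc(Br)cc(Br)c1Oc1cc(Br)c(Br)c(Br)c1Oc1ccc(Br)cc1N
F3 | step 9 | 5‑bromo‑2‑[2,3,4‑tribromo‑6‑(2,4‑dibromo‑6‑methoxyphenoxy)phenoxy]benzenediazonium p‑toluenesulfonate | COc1cc(Br)cc(Br)c1Oc1cc(Br)c(Br)c(Br)c1Oc1ccc(Br)cc1[N+]#N.Cc1ccc(cc1)S([O-])(=O)=O
F0 | step 7 | none | none
F4 | step 5 | 1,2,3‑tribromo‑4‑(2‑bromoethoxy)‑5‑(2,4‑dibromo‑6‑methoxyphenoxy)benzene | COc1cc(Br)cc(Br)c1Oc1cc(Br)c(Br)c(Br)c1OCCBr
F5 | step 2 | 1,5‑dibromo‑2‑(4‑bromo‑2‑nitrophenoxy)‑3‑methoxybenzene | COc1cc(Br)cc(Br)c1Oc1ccc(Br)cc1[N+](=O)[O-]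
F6 | step 2 | 5‑bromo‑2‑(2,4‑dibromo‑6‑methoxyphenoxy)aniline | COc1cc(Br)cc(Br)c1Oc1ccc(Br)cc1N
F7 | step 2 | 5‑bromo‑2‑(2,4‑dibromo‑6‑methoxyphenoxy)benzenediazonium hydrogensulfate | COc1cc(Br)cc(Br)c1Oc1ccc(Br)cc1[N+]#N.OS(=O)(=O)[O-]
A1 | alternative 1 | 2‑[3,4,5‑tribromo‑2‑(4‑bromo‑2‑iodophenoxy)phenyl]‑4,4,5,5‑tetramethyl‑1,3,2‑dioxaborolane | CC1(C)OB(c2cc(Br)c(Br)c(Br)c2Oc2ccc(Br)cc2I)OC1(C)C
A2 | alternative 1 | 2,3,4‑tribromothiophene 1,1‑dioxide | O=S1(=O)C=C(Br)C(Br)=C1Br
A3 | alternative 1 | 2‑[(4‑bromo‑2‑iodophenoxy)ethynyl]‑4,4,5,5‑tetramethyl‑1,3,2‑dioxaborolane | CC1(C)OB(C#COc2ccc(Br)cc2I)OC1(C)C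
A4 | alternative 2 | 2‑{3,5‑dibromo‑2‑[3,4,5‑tribromo‑2‑(4‑bromo‑2‑iodophenoxy)phenoxy]phenyl}‑4,4,5,5‑tetramethyl‑1,3,2‑dioxaborolane | CC1(C)OB(c2cc(Br)cc(Br)c2Oc2cc(Br)c(Br)c(Br)c2Oc2ccc(Br)cc2I)OC1(C)C
A5 | alternative 2 | 3,5‑dibromo‑2H‑pyran‑2‑one | O=c1occ(Br)cc1Br
A6 | alternative 2 | 2‑{[3,4,5‑tribromo‑2‑(4‑bromo‑2‑iodophenoxy)phenoxy]ethynyl}‑4,4,5,5‑tetramethyl‑1,3,2‑dioxaborolane | CC1(C)OB(C#COc2cc(Br)c(Br)c(Br)c2Oc2ccc(Br)cc2I)OC1(C)C
A7 | alternative 3 | O‑methyl ether of the target (identical with 18) | COc1cc(Br)cc(Br)c1Oc1cc(Br)c(Br)c(Br)c1Oc1ccc(Br)cc1I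
A8 | alternative 3 | 4‑bromo‑2‑(trimethylsilyl)phenyl trifluoromethanesulfonate | C[Si](C)(C)c1cc(Br)ccc1OS(=O)(=O)C(F)(F)F
A9 | alternative 3 | perfluorohexyl iodide (1‑iodotridecafluorohexane) | FC(F)(F)C(F)(F)C(F)(F)C(F)(F)C(F)(F)C(F)(F)I
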